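**Assumption:** the target has no stereocenters, so it is achiral and no stereocontrol is needed anywhere in the route.

## Retrosynthetic overview
- The last bond made is C2–C1′, by addition of a 2,4-bis(silyloxy)phenyl radical to C2 of a 2-unsubstituted 3-prenylchromone (radical Heck-type arylation), followed by desilylation.
- The pyranone ring is closed from a 2-hydroxyaryl ketone and DMF-DMA. The C3 prenyl is carried in as the 5-methylhex-4-enoyl side chain of that ketone.
- The 6,8-diprenyls come from symmetric double C-prenylation of a 2-acylphloroglucinol.
- Ring order: benzene ring A is built first by a [3+3] cyclization of an acetylacetone dianion with malonyl dichloride, then the pyranone ring C. Ring B is a resorcinol-derived aryl iodide attached last.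

## Route

**Step 1**
Reactants: 1 acetylacetone; 2 prenyl bromide
Product: 3 8-methylnon-7-ene-2,4-dione
Conditions: NaH (1 equiv), then n-BuLi (1 equiv), THF, 0 °C; then 2 (1 equiv), –78 → 0 °C
Reagents that add atoms: prenyl bromide (2), CC(C)=CCBr, is listed as a reactant; no other atom-adding reagent.
Why: The acetylacetone 1,3-dianion alkylates at its more basic terminal carbon (Hauser–Weiler dianion alkylation), giving the homoprenyl ketone that becomes the C3-prenyl unit.

**Step 2**
Reactants: 3; 4 malonyl dichloride
Product: 5 5-methyl-1-(2,4,6-trihydroxyphenyl)hex-4-en-1-one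
Conditions: 3, NaH (1 equiv), n-BuLi (1 equiv), THF, 0 °C; then add to 4 (1 equiv), –78 → 25 °C; aq. NH4Cl
Reagents that add atoms: malonyl dichloride (4), ClC(=O)CC(Cl)=O, is listed as a reactant; no other atom-adding reagent.
Why: Proposed new method: the terminal carbon of the dianion is acylated by one COCl, and the central carbon then closes onto the second COCl (6-ring Dieckmann/Claisen-type acylation), enolizing to the 2-acylphloroglucinol. The closest known reactions are biomimetic polyketide Claisen cyclizations and [3+3] cyclizations of 1,3-dicarbonyl dianions with malonyl-type 1,3-dielectrophiles. This builds ring A with the keto side chain in place.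

**Step 3**
Reactants: 5; 2 prenyl bromide (2.1 equiv)
Product: 6 1-(2,4,6-trihydroxy-3,5-bis(3-methylbut-2-enyl)phenyl)-5-methylhex-4-en-1-one
Conditions: NaOMe (3 equiv), MeOH, 0 °C → 25 °C, 4 h
Reagents that add atoms: prenyl bromide (2), CC(C)=CCBr, is listed as a reactant; no other atom-adding reagent.
Why: Acylphloroglucinols undergo C-alkylation at the two equivalent positions flanked by phenoxides (as in hop acid syntheses), so both ring-A prenyls (future C6 and C8) are installed in one operation with no regiochemical choice.

**Step 4**
Reactants: 6; 7 N,N-dimethylformamide dimethyl acetal (DMF-DMA)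
Product: 8 5,7-dihydroxy-3,6,8-tris(3-methylbut-2-enyl)-4H-chromen-4-one
Conditions: 7 (4 equiv), toluene, 100 °C, 6 h; then AcOH, 50 °C, 1 h
Reagents that add atoms: DMF-DMA (7), CN(C)C(OC)OC, is listed as a reactant; it supplies the C2–H carbon.
Why: Enaminone formation at the α-CH2 followed by phenol attack and loss of HNMe2 (3-alkylchromone synthesis from o-hydroxyaryl alkyl ketones). The two ortho OH groups are equivalent by symmetry, and the hindered 4-OH flanked by two prenyls resists O-methylation.

**Step 5**
Reactants: 9 resorcinol; 10 tert-butyldimethylsilyl chloride (TBSCl)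
Product: 11 1,3-bis(tert-butyldimethylsilyloxy)benzene
Conditions: 10 (2.4 equiv), imidazole (3 equiv), DMF, 25 °C, 4 h
Reagents that add atoms: TBSCl (10), CC(C)(C)[Si](C)(C)Cl, is listed as a reactant.
Why: Standard silylation masks both phenols so the later aryl radical cannot cyclize onto an ortho O–H, and the silyl ethers are removable under non-acidic conditions that the prenyl groups tolerate.

**Step 6**
Reactants: 11; 12 N-iodosuccinimide (NIS)
Product: 13 4-iodo-1,3-bis(tert-butyldimethylsilyloxy)benzene, i.e. 1-iodo-2,4-bis(TBSO)benzene
Conditions: 12 (1.0 equiv), MeCN, 0 °C → 25 °C, 2 h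
Reagents that add atoms: NIS (12), O=C1CCC(=O)N1I, is listed as a reactant; it supplies I.
Why: Electrophilic aromatic iodination occurs at the position ortho to one OSi group and para to the other (C4), giving the aryl radical precursor.

**Step 7**
Reactants: 8; 13 (3 equiv)
Product: 14 2-[2,4-bis(TBSO)phenyl]-5,7-dihydroxy-3,6,8-tris(3-methylbut-2-enyl)chromen-4-one
Conditions: Pd(OAc)2 (10 mol%), Xantphos (20 mol%), K3PO4 (3 equiv), DMA, blue LEDs (456 nm), 35 °C, 24 h
Reagents that add atoms: none (the aryl group is delivered by 13, which is a listed reactant).
Why: Proposed new method: photoexcited Pd(0) transfers an electron to the aryl iodide, and the resulting nucleophilic 2,4-dialkoxyaryl radical adds to C2, the unsubstituted β-carbon of the chromone enone (C3 is blocked by prenyl); this forms the key C2–C1′ bond. The tertiary α-keto radical at C3 recombines with Pd(I) and undergoes β-H elimination, restoring the C2=C3 bond at the flavone oxidation level. The closest known reaction type is the visible-light Pd-radical Heck reaction of aryl iodides with electron-poor alkenes. The electron-rich aryl radical is polarity-matched to the electron-poor enone and mismatched to the three electron-rich, hindered trisubstituted prenyl alkenes.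

**Step 8**
Reactants: 14
Product: 15 Artelasticin (5,7,2′,4′-tetrahydroxy-3,6,8-triprenylflavone)
Conditions: TBAF (4 equiv), AcOH (4 equiv), THF, 0 °C, 30 min
Reagents that add atoms: none (fluoride leaves as TBSF; the new O–H hydrogens come from workup).
Why: Buffered fluoride cleaves aryl silyl ethers without acid or strong base, so the prenyl alkenes, which cyclize under acid, and the flavone core are untouched.

## Compound list
1 | acetylacetone | CC(=O)CC(C)=O | starting material
2 | prenyl bromide | CC(C)=CCBr | starting material
3 | 8-methylnon-7-ene-2,4-dione | CC(=O)CC(=O)CCC=C(C)C | intermediate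
4 | malonyl dichloride | ClC(=O)CC(Cl)=O | starting material
5 | 5-methyl-1-(2,4,6-trihydroxyphenyl)hex-4-en-1-one | CC(C)=CCCC(=O)c1c(O)cc(O)cc1O | intermediate
6 | 1-(2,4,6-trihydroxy-3,5-diprenylphenyl)-5-methylhex-4-en-1-one | CC(C)=CCCC(=O)c1c(O)c(CC=C(C)C)c(O)c(CC=C(C)C)c1O | intermediate
7 | DMF-DMA | CN(C)C(OC)OC | starting material
8 | 5,7-dihydroxy-3,6,8-triprenylchromone | CC(C)=CCc1coc2c(CC=C(C)C)c(O)c(CC=C(C)C)c(O)c2c1=O | intermediate
9 | resorcinol | Oc1cccc(O)c1 | starting material
10 | TBSCl | CC(C)(C)[Si](C)(C)Cl | starting material
11 | 1,3-bis(TBSO)benzene | CC(C)(C)[Si](C)(C)Oc1cccc(O[Si](C)(C)C(C)(C)C)c1 | intermediate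
12 | N-iodosuccinimide | O=C1CCC(=O)N1I | starting material
13 | 1-iodo-2,4-bis(TBSO)benzene | CC(C)(C)[Si](C)(C)Oc1ccc(I)c(O[Si](C)(C)C(C)(C)C)c1 | intermediate
14 | 2-[2,4-bis(TBSO)phenyl]-5,7-dihydroxy-3,6,8-triprenylchromone | CC(C)=CCc1c(O)c(CC=C(C)C)c2oc(-c3ccc(O[Si](C)(C)C(C)(C)C)cc3O[Si](C)(C)C(C)(C)C)c(CC=C(C)C)c(=O)c2c1O | intermediate
15 | Artelasticin | CC(C)=CCc1c(O)c(CC=C(C)C)c2oc(-c3ccc(O)cc3O)c(CC=C(C)C)c(=O)c2c1O | target

## Totals
- **Total steps:** 8.
- **Longest linear sequence:** 6 steps (1 → 2 → 3 → 4 → 7 → 8).

## Three steps most likely to fail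
1. **Step 7 (radical arylation).** Possible problems are competing aryl-radical addition to the prenyl alkenes, 1,5-hydrogen transfer from the ortho silyl group, and deactivation of the chromone as its 7-phenolate.
   - Fallback: change the approach to a Claisen–Schmidt condensation of ketone 6 with 2,4-dihydroxybenzaldehyde (from resorcinol by Vilsmeier formylation) to give the α-prenyl-2′-hydroxychalcone, then oxidative cyclization (I2/DMSO) to the flavone.
2. **Step 2 ([3+3] dianion/malonyl dichloride cyclization).** Malonyl dichloride can form ketenes or O-acylated and oligomeric products.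
   - Fallback: acylate the dianion of 3 with methyl malonyl chloride to give the linear triketo ester, then close the ring in a separate base-mediated Claisen cyclization.
3. **Step 3 (double C-prenylation).** This may give mono-, tri- or O-prenylated and dearomatized products.
   - Fallback: pre-install the ring-A prenyls before ring formation, using a bis(homoprenyl) acetylacetone and prenylmalonyl dichloride in a [3+3] cyclization.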